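The other capture product and the target grow side by side in this flask, so I follow their ratio: when one rate of formation is divided by the other, time drops out.

| flask | substrate | first nucleophile | second nucleophile | capture agent | remark | time |
|---|---|---|---|---|---|---|
| Tuesday's | 0.50 M | 0.60 M | 1 M | 0.15 M | the very flask that is asked about, followed so far |  |
| flask | 0.50 M | 0.600 M | 1.00 M | 0.150 M |  | 20 h |

Tuesday's run (percent of the substrate charged)

| time / h | other capture product / % | target / % |
|---|---|---|
| 0.250 | 29 | 11 |
| 0.833 | 51 | 24 |
| 1.33 | 59 | 30 |
| 2.00 | 61 | 33 |
| 3.00 | 66 | 32 |
| 4.00 | 65 | 35 |

(each reading ± 2 percentage points)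

* ratio of other capture product to target at 1.0 min
* ratio of other capture product to target at 20 h



My reckoning starts from the last 3 readings of Tuesday's run, from 2.00 h on, whose summed products give a ratio of 1.92. If each nucleophile is lost mole for mole with its product, the run averaged about 0.517 M of first nucleophile and 0.840 M of second. Dividing the product ratio by this nucleophile ratio gives 1.18, which I call s, the selectivity factor: product ratio per unit of the ratio of second to first nucleophile. At 1.0 min the nucleophiles stand as charged, so I expect s times 1.00 M over 0.600 M, or 1.97. The two products already add up to 100% at 4.00 h, so I keep 1.92 for 20 h.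

The forecast gives 2.2 and 1.95. Its early value stands above mine, since “The 15 min point hints at slightly higher”.

The flask gives 1.98 at 1.0 min and 1.92 at 20 h.

    open intermediate + capture agent → trapped intermediate (k = 2.30 L mol⁻¹ h⁻¹)
    first nucleophile + open intermediate → target (k = 18.7 L mol⁻¹ h⁻¹)
    open intermediate → side product (k = 0.350 h⁻¹)
    substrate ⇌ open intermediate (K = 0.141, k = 4.73 h⁻¹)
    second nucleophile + open intermediate → other capture product (k = 22.2 L mol⁻¹ h⁻¹)

With concentrations as charged, the open intermediate has a half-life of 0.062 h by capture with the first nucleophile alone, shorter than 2.0 h by the capture agent, and at 20.0 h this flask holds 1.18% trapped intermediate beside 64.2% other capture product and 33.4% target. Carried to the neighbouring flask with 1.0 M of first nucleophile, s times the charged ratio of second to first nucleophile reckons to 1.18, and that flask gives 1.19 at 1.0 min.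

(The readings stem from a simulated flask for an exercise; the scatter is artificial.)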